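## Retrosynthetic overview

The strategy rests on the C3–C4 unit of the chroman. C3, the only stereocentre, carries ring B through C1′; C4 carries ring A through C4a; C2 is still absent. This is the pattern of a vinylboron ate complex after 1,2-shift of an aryl group to the boron-bearing carbon and arylation of the terminal carbon.
Key disconnection: C3–C1′ and C4–C4a are formed together in a palladium-catalysed enantioselective conjunctive coupling of vinylboronic pinacol ester, a ring B aryllithium and a ring A aryl bromide; boron stays on C3.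
C2 is then added by Matteson homologation of the C3 boronate and oxidised to the alcohol. The C8 aldehyde is introduced ortho to the freed C8a phenol, whose only open ortho carbon is C8.
Ring order: rings A and B come from 2-bromo-3-methoxyphenol and resorcinol. Ring C (the pyran ring, O1–C2 bond) is the only ring formed, by Mitsunobu etherification, before global MOM removal.

Key step: step 6

Remark on supply: 2-bromo-3-methoxyphenol, resorcinol, prenyl bromide and vinylboronic acid pinacol ester are taken as catalogue compounds.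
Remark on the ligand: the (Sp,Sp)-configured ferrocenyl bisphosphine named in step 6 is assumed to deliver the (R)-boronate. If the sense proves opposite, its (Rp,Rp) antipode is used with no other change.

## Route

Step 1
Reactants: 1 2-bromo-3-methoxyphenol
Product: 2 (2-bromo-3-methoxyphenoxy)(tert-butyl)dimethylsilane
Conditions: TBSCl, imidazole, DMF, rt
Reagents that add atoms: tert-butyldimethylsilyl chloride, CC(C)(C)[Si](C)(C)Cl
Why: Imidazole-promoted O-silylation of a phenol; the silyl ether masks the future C8a–OH, tolerates the iridium, lithium and palladium chemistry, and is later removed by fluoride without loss of MOM ethers.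

Step 2
Reactants: 2 (2-bromo-3-methoxyphenoxy)(tert-butyl)dimethylsilane
Product: 4 4-bromo-3-(tert-butyldimethylsilyloxy)-5-methoxyphenol, via aryl pinacol boronate 3 (not isolated)
Conditions: [Ir(OMe)(cod)]2 (cod = cycloocta-1,5-diene, 1.5 mol%), 4,4′-di-tert-butyl-2,2′-bipyridine (3 mol%), B2pin2, THF, 80 °C; then aq. KHSO5 (as 2KHSO5·KHSO4·K2SO4), acetone, 0 °C → rt
Reagents that add atoms: potassium peroxymonosulfate, [K+].[O-]S(=O)(=O)OO
Why: Sterically governed iridium-catalysed aromatic C–H borylation of the 1,2,3-trisubstituted arene should take the one C–H with no ortho neighbour (para to bromine, the future C7) and tolerates C–Br, and peroxymonosulfate oxidation of the C–B bond in the same flask gives the phenol.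

Step 3
Reactants: 4 4-bromo-3-(tert-butyldimethylsilyloxy)-5-methoxyphenol
Product: 5 [2-bromo-3-methoxy-5-(methoxymethoxy)phenoxy](tert-butyl)dimethylsilane
Conditions: MOMCl, i-Pr2NEt, CH2Cl2, 0 °C → rt
Reagents that add atoms: chloromethyl methyl ether, COCCl
Why: Base-mediated O-alkylation of the phenol caps the future C7–OH as a MOM ether, so the two ring A oxygens are differentiated (silyl on the future C8a–O, MOM on the future C7–O).

Step 4
Reactants: 6 resorcinol
Product: 7 1,3-bis(methoxymethoxy)benzene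
Conditions: NaH, DMF, 0 °C; MOMCl, 0 °C → rt
Reagents that add atoms: chloromethyl methyl ether, COCCl
Why: Double Williamson-type O-alkylation of the bis-phenoxide; the MOM ethers direct both later lithiations and survive the basic, organometallic and fluoride steps.

Step 5
Reactants: 7 1,3-bis(methoxymethoxy)benzene; 8 prenyl bromide (1-bromo-3-methylbut-2-ene)
Product: 10 1,3-bis(methoxymethoxy)-2-(3-methylbut-2-en-1-yl)benzene, via 2,6-bis(methoxymethoxy)phenyllithium 9 (not isolated)
Conditions: n-BuLi, THF, 0 °C; CuI (10 mol%), 8, −78 °C → rt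
Reagents that add atoms: none
Why: Directed ortho-metalation between the two cooperating MOM ethers, then copper-catalysed allylation of the aryllithium at the unhindered CH2 terminus of prenyl bromide, fixes the prenyl group on the future C3′.

Step 6
Reactants: 10 1,3-bis(methoxymethoxy)-2-(3-methylbut-2-en-1-yl)benzene; 11 vinylboronic acid pinacol ester (2-ethenyl-4,4,5,5-tetramethyl-1,3,2-dioxaborolane); 5 [2-bromo-3-methoxy-5-(methoxymethoxy)phenoxy](tert-butyl)dimethylsilane
Product: 14 2-[(1R)-1-[2,4-bis(methoxymethoxy)-3-(3-methylbut-2-en-1-yl)phenyl]-2-[2-(tert-butyldimethylsilyloxy)-6-methoxy-4-(methoxymethoxy)phenyl]ethyl]-4,4,5,5-tetramethyl-1,3,2-dioxaborolane, via 2,4-bis(methoxymethoxy)-3-(3-methylbut-2-en-1-yl)phenyllithium 12 (not isolated), via lithium aryl(vinyl)(pinacolato)borate 13 (not isolated)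
Conditions: n-BuLi (0.95 equiv relative to 10), THF, 0 °C; 11, −78 °C → rt; then 5, Pd(OAc)2 (3 mol%), (Sp,Sp)-1,1′-bis[bis(4-methoxy-3,5-dimethylphenyl)phosphino]-2,2′-bis[(R)-α-(dimethylamino)benzyl]ferrocene (3.6 mol%), NaOTf, THF, 60 °C
Reagents that add atoms: none
Why: n-BuLi removes the C4–H of 10, the only ring hydrogen ortho to a MOM ether (directed ortho-metalation), giving halide-free aryllithium 12, which adds to boron of 11 to give ate complex 13. Oxidative addition of 5 to zerovalent palladium and bromide removal by NaOTf give a cationic aryl complex of divalent palladium that binds the vinyl group of 13; the ring B aryl group then shifts from boron to the boron-bearing carbon anti to palladium while palladium bonds the terminal carbon, and reductive elimination forms C4–C4a. The closest known reaction is the palladium-catalysed enantioselective conjunctive cross-coupling of vinylboron ate complexes with aryl electrophiles, aryl bromides included when a triflate salt scavenges halide. No ring is closed. C3 is the one new stereocentre and should be set (R) by the enantioface of the vinyl group bound by the chiral bisphosphine–palladium aryl complex. The step needs the metallate shift to outrun direct transmetalation and β-hydride elimination, which the wide-bite-angle ligand and the absence of free halide favour; in 5 the methoxy methyl and the silyl group can turn toward their C–H neighbours, so only two oxygen atoms flank the C–Br carbon.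

Step 7
Reactants: 14 the (R)-C3 pinacol boronate of step 6
Product: 16 2-[(2R)-2-[2,4-bis(methoxymethoxy)-3-(3-methylbut-2-en-1-yl)phenyl]-3-[2-(tert-butyldimethylsilyloxy)-6-methoxy-4-(methoxymethoxy)phenyl]propyl]-4,4,5,5-tetramethyl-1,3,2-dioxaborolane, via lithium chloromethyl borate complex 15 (not isolated)
Conditions: BrCH2Cl, n-BuLi, THF, −78 °C → rt
Reagents that add atoms: bromochloromethane, ClCBr
Why: Matteson homologation: chloromethyllithium generated in the presence of 14 adds to boron, and on warming C3 migrates to the CH2 carbon with loss of chloride and retention of configuration, so C2 is added and C3 stays (R).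

Step 8
Reactants: 16 the homologated primary pinacol boronate
Product: 17 (2R)-2-[2,4-bis(methoxymethoxy)-3-(3-methylbut-2-en-1-yl)phenyl]-3-[2-(tert-butyldimethylsilyloxy)-6-methoxy-4-(methoxymethoxy)phenyl]propan-1-ol
Conditions: NaBO3·4H2O, THF–H2O, rt
Reagents that add atoms: sodium perborate tetrahydrate, [Na+].[O-]OB=O.O.O.O.O
Why: Peroxoborate oxidation of the primary C–B bond (1,2-shift from boron to oxygen) gives the C2 alcohol under mild conditions that should spare the aryl silyl ether, the MOM ethers and the prenyl alkene; C3 is not involved.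

Step 9
Reactants: 17 the C2 alcohol with silylated C8a oxygen
Product: 18 (2R)-2-[2,4-bis(methoxymethoxy)-3-(3-methylbut-2-en-1-yl)phenyl]-3-[2-hydroxy-6-methoxy-4-(methoxymethoxy)phenyl]propan-1-ol
Conditions: TBAF, AcOH, THF, 0 °C
Reagents that add atoms: none
Why: Fluoride cleavage of the aryl silyl ether frees only the C8a phenol, the MOM ethers being inert to fluoride, and acetic acid buffers the phenoxide.

Step 10
Reactants: 18 the C8a phenol with free C2 alcohol
Product: 20 3-[(2R)-2-[2,4-bis(methoxymethoxy)-3-(3-methylbut-2-en-1-yl)phenyl]-3-hydroxypropyl]-2-hydroxy-4-methoxy-6-(methoxymethoxy)benzaldehyde, via C8-hydroxymethyl phenol 19 (not isolated)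
Conditions: MgCl2, Et3N, (CH2O)n, MeCN, reflux
Reagents that add atoms: paraformaldehyde (formaldehyde source), C=O
Why: Magnesium-phenoxide-directed ortho-formylation (Casnati–Skattebøl): formaldehyde is delivered within the magnesium chelate to the only free ortho carbon of the C8a phenol, C8 (the other ortho carbon is C4a), and a second formaldehyde oxidises the hydroxymethyl group by hydride transfer, so the regiochemistry is fixed by the substitution pattern.

Step 11
Reactants: 20 the C8 aldehyde with free C8a phenol and C2 alcohol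
Product: 21 (3R)-3-[2,4-bis(methoxymethoxy)-3-(3-methylbut-2-en-1-yl)phenyl]-5-methoxy-7-(methoxymethoxy)-3,4-dihydro-2H-1-benzopyran-8-carbaldehyde
Conditions: PPh3, DIAD, THF (0.02 M), 0 °C → rt
Reagents that add atoms: none
Why: Intramolecular Mitsunobu etherification: the acidic salicylaldehyde-type C8a–OH, the only free phenol, displaces the activated primary C2–OH in a 6-exo-tet closure of ring C; C3 is untouched and stays (R).

Step 12
Reactants: 21 the tris-MOM chroman aldehyde
Product: 22 (3R)-3-[2,4-dihydroxy-3-(3-methylbut-2-en-1-yl)phenyl]-7-hydroxy-5-methoxy-3,4-dihydro-2H-1-benzopyran-8-carbaldehyde (CNP0399843.1)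
Conditions: 3 M aq. HCl, MeOH, 40 °C
Reagents that add atoms: none
Why: Acid-catalysed acetal methanolysis removes the three MOM ethers; dilute aqueous-methanolic acid at mild temperature is the usual way to unmask ortho-prenyl phenols without cyclisation onto the alkene, and water keeps the aldehyde free.

## Compound list

1 | 2-bromo-3-methoxyphenol | COc1cccc(O)c1Br | starting material
2 | (2-bromo-3-methoxyphenoxy)(tert-butyl)dimethylsilane | COc1cccc(O[Si](C)(C)C(C)(C)C)c1Br | intermediate
3 | tert-butyl[2-bromo-3-methoxy-5-(4,4,5,5-tetramethyl-1,3,2-dioxaborolan-2-yl)phenoxy]dimethylsilane | COc1cc(B2OC(C)(C)C(C)(C)O2)cc(O[Si](C)(C)C(C)(C)C)c1Br | intermediate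
4 | 4-bromo-3-(tert-butyldimethylsilyloxy)-5-methoxyphenol | COc1cc(O)cc(O[Si](C)(C)C(C)(C)C)c1Br | intermediate
5 | [2-bromo-3-methoxy-5-(methoxymethoxy)phenoxy](tert-butyl)dimethylsilane | COc1cc(OCOC)cc(O[Si](C)(C)C(C)(C)C)c1Br | intermediate
6 | resorcinol | Oc1cccc(O)c1 | starting material
7 | 1,3-bis(methoxymethoxy)benzene | COCOc1cccc(OCOC)c1 | intermediate
8 | prenyl bromide (1-bromo-3-methylbut-2-ene) | CC(C)=CCBr | starting material
9 | 2,6-bis(methoxymethoxy)phenyllithium | [Li]c1c(OCOC)cccc1OCOC | intermediate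
10 | 1,3-bis(methoxymethoxy)-2-(3-methylbut-2-en-1-yl)benzene | COCOc1cccc(OCOC)c1CC=C(C)C | intermediate
11 | vinylboronic acid pinacol ester | C=CB1OC(C)(C)C(C)(C)O1 | starting material
12 | 2,4-bis(methoxymethoxy)-3-(3-methylbut-2-en-1-yl)phenyllithium | [Li]c1ccc(OCOC)c(CC=C(C)C)c1OCOC | intermediate
13 | lithium [2,4-bis(methoxymethoxy)-3-(3-methylbut-2-en-1-yl)phenyl](ethenyl)(pinacolato)borate | [Li+].C=C[B-]1(c2ccc(OCOC)c(CC=C(C)C)c2OCOC)OC(C)(C)C(C)(C)O1 | intermediate
14 | 2-[(1R)-1-[2,4-bis(methoxymethoxy)-3-(3-methylbut-2-en-1-yl)phenyl]-2-[2-(tert-butyldimethylsilyloxy)-6-methoxy-4-(methoxymethoxy)phenyl]ethyl]-4,4,5,5-tetramethyl-1,3,2-dioxaborolane | COc1cc(OCOC)cc(O[Si](C)(C)C(C)(C)C)c1C[C@H](c1ccc(OCOC)c(CC=C(C)C)c1OCOC)B1OC(C)(C)C(C)(C)O1 | intermediate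
15 | lithium (chloromethyl)[(1R)-1-[2,4-bis(methoxymethoxy)-3-(3-methylbut-2-en-1-yl)phenyl]-2-[2-(tert-butyldimethylsilyloxy)-6-methoxy-4-(methoxymethoxy)phenyl]ethyl](pinacolato)borate | COc1cc(OCOC)cc(O[Si](C)(C)C(C)(C)C)c1C[C@H](c1ccc(OCOC)c(CC=C(C)C)c1OCOC)[B-]1(CCl)OC(C)(C)C(C)(C)O1.[Li+] | intermediate
16 | 2-[(2R)-2-[2,4-bis(methoxymethoxy)-3-(3-methylbut-2-en-1-yl)phenyl]-3-[2-(tert-butyldimethylsilyloxy)-6-methoxy-4-(methoxymethoxy)phenyl]propyl]-4,4,5,5-tetramethyl-1,3,2-dioxaborolane | COc1cc(OCOC)cc(O[Si](C)(C)C(C)(C)C)c1C[C@H](c1ccc(OCOC)c(CC=C(C)C)c1OCOC)CB1OC(C)(C)C(C)(C)O1 | intermediate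
17 | (2R)-2-[2,4-bis(methoxymethoxy)-3-(3-methylbut-2-en-1-yl)phenyl]-3-[2-(tert-butyldimethylsilyloxy)-6-methoxy-4-(methoxymethoxy)phenyl]propan-1-ol | COc1cc(OCOC)cc(O[Si](C)(C)C(C)(C)C)c1C[C@H](c1ccc(OCOC)c(CC=C(C)C)c1OCOC)CO | intermediate
18 | (2R)-2-[2,4-bis(methoxymethoxy)-3-(3-methylbut-2-en-1-yl)phenyl]-3-[2-hydroxy-6-methoxy-4-(methoxymethoxy)phenyl]propan-1-ol | COc1cc(OCOC)cc(O)c1C[C@H](c1ccc(OCOC)c(CC=C(C)C)c1OCOC)CO | intermediate
19 | (2R)-2-[2,4-bis(methoxymethoxy)-3-(3-methylbut-2-en-1-yl)phenyl]-3-[2-hydroxy-3-(hydroxymethyl)-6-methoxy-4-(methoxymethoxy)phenyl]propan-1-ol | COc1cc(OCOC)c(CO)c(O)c1C[C@H](c1ccc(OCOC)c(CC=C(C)C)c1OCOC)CO | intermediate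
20 | 3-[(2R)-2-[2,4-bis(methoxymethoxy)-3-(3-methylbut-2-en-1-yl)phenyl]-3-hydroxypropyl]-2-hydroxy-4-methoxy-6-(methoxymethoxy)benzaldehyde | COc1cc(OCOC)c(C=O)c(O)c1C[C@H](c1ccc(OCOC)c(CC=C(C)C)c1OCOC)CO | intermediate
21 | (3R)-3-[2,4-bis(methoxymethoxy)-3-(3-methylbut-2-en-1-yl)phenyl]-5-methoxy-7-(methoxymethoxy)-3,4-dihydro-2H-1-benzopyran-8-carbaldehyde | COc1cc(OCOC)c(C=O)c2c1C[C@H](c1ccc(OCOC)c(CC=C(C)C)c1OCOC)CO2 | intermediate
22 | (3R)-3-[2,4-dihydroxy-3-(3-methylbut-2-en-1-yl)phenyl]-7-hydroxy-5-methoxy-3,4-dihydro-2H-1-benzopyran-8-carbaldehyde | COc1cc(O)c(C=O)c2c1C[C@H](c1ccc(O)c(CC=C(C)C)c1O)CO2 | target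

## Step count and risk

Total step count: 12 (steps 1–3 for the ring A bromide, steps 4–5 for the ring B arene, steps 6–12 from the coupling to the target).
Longest linear sequence: 10 steps (1, 2, 3, 6, 7, 8, 9, 10, 11, 12).

Steps most likely to fail:

1. Step 6. Oxidative addition of the electron-rich, di-ortho-oxygenated bromide and binding of the vinyl borate to the crowded aryl palladium complex may be slow, so that ate complex 13 is lost to direct cross-coupling or protodeboronation and the yield or enantioselectivity drops. The fallback forms the same C3–C1′ bond and the same boronate by stoichiometric lithiation–borylation; it sets out from 5 and from aryllithium 12 and returns to the route at 14. Stille vinylation of 5 (Bu3SnCH=CH2, Pd(PPh3)4, toluene, 110 °C) should give tert-butyl[2-ethenyl-3-methoxy-5-(methoxymethoxy)phenoxy]dimethylsilane F1. Hydroboration with 9-BBN-H (THF, rt) gives 9-[2-[2-(tert-butyldimethylsilyloxy)-6-methoxy-4-(methoxymethoxy)phenyl]ethyl]-9-borabicyclo[3.3.1]nonane F2, which is oxidised in the same flask (NaBO3·4H2O) to 2-[2-(tert-butyldimethylsilyloxy)-6-methoxy-4-(methoxymethoxy)phenyl]ethan-1-ol F3. Mitsunobu esterification with 2,4,6-triisopropylbenzoic acid (PPh3, DIAD, THF) gives 2-[2-(tert-butyldimethylsilyloxy)-6-methoxy-4-(methoxymethoxy)phenyl]ethyl 2,4,6-triisopropylbenzoate F4. Aryllithium 12, made from 10 as in step 6, is quenched with 2-isopropoxy-4,4,5,5-tetramethyl-1,3,2-dioxaborolane to give 2-[2,4-bis(methoxymethoxy)-3-(3-methylbut-2-en-1-yl)phenyl]-4,4,5,5-tetramethyl-1,3,2-dioxaborolane F5. Deprotonation of F4 with s-BuLi and (−)-sparteine (Et2O, −78 °C, kept cold so that ring lithiation does not compete) gives the configurationally stable (S)-α-lithiated triisopropylbenzoate F6, which adds F5 with retention to give the lithium borate complex F7. On warming (MgBr2·OEt2, MeOH), the ring B aryl group migrates from boron to carbon with inversion and loss of triisopropylbenzoate, which should give 14 with the (R) configuration.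

2. Step 12. Once the phenols flanking the prenyl group are free, protic acid may promote their cyclisation onto the alkene or hydration of the alkene. The fallback exchanges the MOM ethers for silyl ethers under amine-buffered, non-protic conditions and removes silicon with fluoride; it sets out from 21 and returns at 22. TESOTf with 2,2′-bipyridyl (CH2Cl2, 0 °C → rt) should convert the three aryl MOM ethers into aryl triethylsilyl ethers, giving (3R)-5-methoxy-7-(triethylsilyloxy)-3-[2,4-bis(triethylsilyloxy)-3-(3-methylbut-2-en-1-yl)phenyl]-3,4-dihydro-2H-1-benzopyran-8-carbaldehyde F8. TBAF buffered with AcOH (THF, 0 °C) then frees the three phenols to give 22.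

3. Step 10. The free primary alcohol may consume formaldehyde and tie up magnesium, so that hydroxymethylation at C8, flanked by the phenoxide and the MOM ether, stalls. The fallback runs the formylation before the C2 oxygen exists; it sets out from 16 and returns at 20. TBAF with AcOH (THF, 0 °C) gives 2-[(2R)-2-[2,4-bis(methoxymethoxy)-3-(3-methylbut-2-en-1-yl)phenyl]-3-(4,4,5,5-tetramethyl-1,3,2-dioxaborolan-2-yl)propyl]-3-methoxy-5-(methoxymethoxy)phenol F9. The same MgCl2/Et3N/paraformaldehyde formylation then acts on a substrate whose only hydroxyl is the C8a phenol. It passes through the C8-hydroxymethyl phenol boronate 2-[(2R)-2-[2,4-bis(methoxymethoxy)-3-(3-methylbut-2-en-1-yl)phenyl]-3-(4,4,5,5-tetramethyl-1,3,2-dioxaborolan-2-yl)propyl]-6-(hydroxymethyl)-3-methoxy-5-(methoxymethoxy)phenol F10 and gives 3-[(2R)-2-[2,4-bis(methoxymethoxy)-3-(3-methylbut-2-en-1-yl)phenyl]-3-(4,4,5,5-tetramethyl-1,3,2-dioxaborolan-2-yl)propyl]-2-hydroxy-4-methoxy-6-(methoxymethoxy)benzaldehyde F11. The C–B bond is then oxidised with anhydrous trimethylamine N-oxide (THF, 65 °C), an oxidant that should not trigger Dakin cleavage of the ortho-hydroxy aldehyde, to give 20.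

Further compounds
F1 | step 6 | tert-butyl[2-ethenyl-3-methoxy-5-(methoxymethoxy)phenoxy]dimethylsilane | COc1cc(OCOC)cc(O[Si](C)(C)C(C)(C)C)c1C=C
F2 | step 6 | 9-[2-[2-(tert-butyldimethylsilyloxy)-6-methoxy-4-(methoxymethoxy)phenyl]ethyl]-9-borabicyclo[3.3.1]nonane | COc1cc(OCOC)cc(O[Si](C)(C)C(C)(C)C)c1CCB1C2CCCC1CCC2
F3 | step 6 | 2-[2-(tert-butyldimethylsilyloxy)-6-methoxy-4-(methoxymethoxy)phenyl]ethan-1-ol | COc1cc(OCOC)cc(O[Si](C)(C)C(C)(C)C)c1CCO
F4 | step 6 | 2-[2-(tert-butyldimethylsilyloxy)-6-methoxy-4-(methoxymethoxy)phenyl]ethyl 2,4,6-triisopropylbenzoate | COc1cc(OCOC)cc(O[Si](C)(C)C(C)(C)C)c1CCOC(=O)c1c(C(C)C)cc(C(C)C)cc1C(C)C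
F5 | step 6 | 2-[2,4-bis(methoxymethoxy)-3-(3-methylbut-2-en-1-yl)phenyl]-4,4,5,5-tetramethyl-1,3,2-dioxaborolane | COCOc1ccc(B2OC(C)(C)C(C)(C)O2)c(OCOC)c1CC=C(C)C
F6 | step 6 | (1S)-2-[2-(tert-butyldimethylsilyloxy)-6-methoxy-4-(methoxymethoxy)phenyl]-1-lithioethyl 2,4,6-triisopropylbenzoate | [Li][C@@H](Cc1c(OC)cc(OCOC)cc1O[Si](C)(C)C(C)(C)C)OC(=O)c1c(C(C)C)cc(C(C)C)cc1C(C)C
F7 | step 6 | lithium [2,4-bis(methoxymethoxy)-3-(3-methylbut-2-en-1-yl)phenyl][(1S)-2-[2-(tert-butyldimethylsilyloxy)-6-methoxy-4-(methoxymethoxy)phenyl]-1-(2,4,6-triisopropylbenzoyloxy)ethyl](pinacolato)borate | [Li+].COCOc1ccc([B-]2(OC(C)(C)C(C)(C)O2)[C@@H](Cc2c(OC)cc(OCOC)cc2O[Si](C)(C)C(C)(C)C)OC(=O)c2c(C(C)C)cc(C(C)C)cc2C(C)C)c(OCOC)c1CC=C(C)C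
F8 | step 12 | (3R)-5-methoxy-7-(triethylsilyloxy)-3-[2,4-bis(triethylsilyloxy)-3-(3-methylbut-2-en-1-yl)phenyl]-3,4-dihydro-2H-1-benzopyran-8-carbaldehyde | COc1cc(O[Si](CC)(CC)CC)c(C=O)c2c1C[C@H](c1ccc(O[Si](CC)(CC)CC)c(CC=C(C)C)c1O[Si](CC)(CC)CC)CO2
F9 | step 10 | 2-[(2R)-2-[2,4-bis(methoxymethoxy)-3-(3-methylbut-2-en-1-yl)phenyl]-3-(4,4,5,5-tetramethyl-1,3,2-dioxaborolan-2-yl)propyl]-3-methoxy-5-(methoxymethoxy)phenol | COc1cc(OCOC)cc(O)c1C[C@H](c1ccc(OCOC)c(CC=C(C)C)c1OCOC)CB1OC(C)(C)C(C)(C)O1
F10 | step 10 | 2-[(2R)-2-[2,4-bis(methoxymethoxy)-3-(3-methylbut-2-en-1-yl)phenyl]-3-(4,4,5,5-tetramethyl-1,3,2-dioxaborolan-2-yl)propyl]-6-(hydroxymethyl)-3-methoxy-5-(methoxymethoxy)phenol | COc1cc(OCOC)c(CO)c(O)c1C[C@H](c1ccc(OCOC)c(CC=C(C)C)c1OCOC)CB1OC(C)(C)C(C)(C)O1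
F11 | step 10 | 3-[(2R)-2-[2,4-bis(methoxymethoxy)-3-(3-methylbut-2-en-1-yl)phenyl]-3-(4,4,5,5-tetramethyl-1,3,2-dioxaborolan-2-yl)propyl]-2-hydroxy-4-methoxy-6-(methoxymethoxy)benzaldehyde | COc1cc(OCOC)c(C=O)c(O)c1C[C@H](c1ccc(OCOC)c(CC=C(C)C)c1OCOC)CB1OC(C)(C)C(C)(C)O1
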